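The runs come from a simulation for an exercise; noise was put on by code.

After 3.00 h at −12 °C the south-east flask still holds 79.7% of its starting material and the west flask 79.4%, although the two differ in both concentration and activator.

south-east run (percent of the starting material charged)

| time / h | ring / % | starting material / % |
|---|---|---|
| 0.833 | 0.3 | 93.6 |
| 1.50 | 0.2 | 88.9 |
| 2.50 | 0.4 | 82.8 |
| 3.00 | 0 | 79.7 |

north-west run (percent of the starting material charged)

| time / min | ring / % | starting material / % |
|---|---|---|
| 3.00 | 0.8 | 55.5 |
| 8.00 | 4.3 | 28.9 |
| 15.0 | 10.2 | 15.5 |
| 25.0 | 16.1 | 7.7 |

west run (percent of the starting material charged)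

| time / h | ring / % | starting material / % |
|---|---|---|
| 0.250 | 0.2 | 97.8 |
| 0.500 | 0.2 | 95.8 |
| 1.33 | 0 | 90.2 |
| 3.00 | 0.1 | 79.4 |

(each reading ± 0.3 percentage points)

A falling amount has a rate g, the inverse of its time constant, with g = ln(charged/remaining)/t. The south-east flask gives g = 0.0756 /h, a time constant of 13.2 h, and the west flask gives 0.0769 /h.

At fixed equivalents, a step between two dissolved partners speeds up in proportion to concentration, so the fair comparison is r = g/c, with c the starting concentration. That gives r_S = 0.869 /M/h for south-east and r_W = 1.24 /M/h for west.

The west flask carries twice the activator per starting material. Suppose one part of r follows the activator and the rest ignores it. Doubling the equivalents then doubles that part, so r_W − r_S is the part belonging to 1.1 equiv. Dividing by r_S gives the activator share φ, the fraction of lost starting material that goes through the activator, a selectivity in the usual term: φ = (r_W − r_S)/r_S = 0.427. An even split would read 0.5. The scatter of 0.3 percentage points puts about 0.0335 on this reading, which holds for −12 °C and the early part of a run.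

If ring forms through the activator, one per starting material, and if φ stays the same on warming, which the two cold runs do not test, then a flask that finishes ends near 42.7% of ring. That estimate is my own reckoning, and it names no leader.

| setting | south-east | north-west | west | amber | red | violet | teal |
|---|---|---|---|---|---|---|---|
| starting material | 0.087 M | 0.14 M | 0.062 M | 0.062 M | 0.062 M | 0.062 M | 0.062 M |
| activator | 1.1 equiv | 1.1 equiv | 2.2 equiv | 1.10 equiv | 1.10 equiv | 1.10 equiv | 1.10 equiv |
| temperature | −12 °C | 37 °C | −12 °C | −5 °C | 55 °C | −35 °C | 25 °C |
| remark | run made earlier | run made earlier | run made earlier |  |  |  |  |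
| time |  |  |  | 5.0 h | 5.0 h | 5.0 h | 5.0 h |

- which flask leads in amount of ring, in percent of the starting material charged ("all alike" within 1.5 percentage points) (amber / red / violet / teal / all alike)
- how much ring is there at the end, in percent of the starting material charged: amber
- how much ring is there at the end, in percent of the starting material charged: red
- how much ring is there at the end, in percent of the starting material charged: violet
- how much ring is there at the end, in percent of the starting material charged: teal



The forecast names teal as leader with 24%, and gives red 14%, amber 0.5% and violet 0%: “Red finishes fast, but losses probably erode it.” Its figure for red stands lower than my estimate, and there the two differ.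

Red ends at 35.7% of ring, ahead of teal at 32.5%, amber at 0.534% and violet at 0%, so red leads.

    starting material + activator → activated form (k = 0.00263 /M/s, Ea = 58.0 kJ/mol)
    activated form → ring (k = 2.00 × 10⁻⁴ /s, Ea = 89.0 kJ/mol)
    starting material + activated form → open dimer (k = 0.00281 /M/s, Ea = 47.0 kJ/mol)
    2 starting material → self-condensation product (k = 0.00377 /M/s, Ea = 69.0 kJ/mol)
    (constants at 25 °C)

Red's starting material, the limiting reagent, stands at 0% by 2.50 h, with 35.7% of ring already there. Read as a share, red's activator has taken up 37.2% of the starting material charged, less than the φ = 0.427 read at −12 °C. Teal, left standing until 50.0 h, has taken up 42.7%, more than red, and holds 37.4% of ring.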